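**Retrosynthetic overview**
- No ring is formed: the coumarin bicycle is bought intact in phenol 1.
- Aryl ether C–O bond: phenol 1 + 3-bromobut-3-en-1-ol 2 ⇒ alkenyl bromide 3 (Mitsunobu).
- Chiral piece: L-malic-acid-derived (S)-α-hydroxy-γ-butyrolactone 4 ⇒ triol 5 by double methyl addition; the only stereocentre is bought in 4.
- Key C(sp2)–C(sp3) bond at the 1,1-disubstituted alkene: 3 + 5, through aminal 6, ⇒ target 7 by a blue-light nickel/iridium deoxygenative alkenylation.

Assumption: 8-hydroxy-7-methoxycoumarin (daphnetin 7-methyl ether) and the benzoxazolium salt of step 3 are bought as catalogue compounds.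

**Step 1**
Reactants: 1 8-hydroxy-7-methoxy-2H-chromen-2-one; 2 3-bromobut-3-en-1-ol
Product: 3 8-[(3-bromobut-3-en-1-yl)oxy]-7-methoxy-2H-chromen-2-one
Conditions: PPh3 (1.3 equiv), DIAD (1.3 equiv), THF, 0 °C to rt
Reagents that add atoms: none
Why: Mitsunobu etherification of the acidic 8-OH with the primary alkoxyphosphonium ion of 2 runs under neutral conditions that leave the lactone and the alkenyl bromide untouched; no stereocentre is involved.

**Step 2**
Reactants: 4 (3S)-3-hydroxyoxolan-2-one
Product: 5 (3S)-4-methylpentane-1,3,4-triol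
Conditions: MeMgBr (4 equiv), THF, 0 °C to rt; then H2O (minimum), Na2SO4, filtration
Reagents that add atoms: methylmagnesium bromide, C[Mg]Br
Why: Double Grignard addition to the lactone carbonyl gives the tertiary carbinol and frees the primary alcohol, while the magnesium alkoxide formed first at the 3-OH suppresses enolisation, so the (S) centre bought in 4 is carried over unchanged.

**Step 3**
Reactants: 3 8-[(3-bromobut-3-en-1-yl)oxy]-7-methoxy-2H-chromen-2-one; 5 (3S)-4-methylpentane-1,3,4-triol
Product: 7 8-{[(6S)-6,7-dihydroxy-7-methyl-3-methylideneoctyl]oxy}-7-methoxy-2H-chromen-2-one, via benzoxazoline aminal 6 (not isolated)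
Conditions: 5 (1.6 equiv), 5,7-di-tert-butyl-3-phenylbenzoxazolium tetrafluoroborate (1.5 equiv), pyridine (1.5 equiv), MTBE/DMA, rt, 20 min; then 3, Ir(ppy)2(dtbbpy)PF6 (1.5 mol%), NiBr2(dtbbpy) (5 mol%), quinuclidine (1.8 equiv), DMA, 450 nm LEDs, rt
Reagents that add atoms: none
Why: Proposed new method: the benzoxazolium salt, kept below the amount of triol, condenses reversibly under pyridine buffering with the least hindered primary OH (the secondary OH is neopentyl-like, the tertiary OH inert at rt) to give aminal 6; photoexcited Ir(ppy)2(dtbbpy)PF6 oxidises the anilinic nitrogen of 6, deprotonation of the aminal C–H and β-scission of the alkyl C–O bond expel the benzoxazolone and the primary radical •CH2CH2CH(OH)CMe2OH, which is trapped by the alkenyl–nickel bromide formed by oxidative addition of 3 to zerovalent nickel, and reductive elimination from trivalent nickel forges the C(sp2)–C(sp3) bond with the alkene fixed at the 1,1-disubstituted position; the stereocentre lies two carbons from the radical and is not touched; the closest known reaction type is the benzoxazolium-mediated nickel metallaphotoredox deoxygenative arylation of mono-alcohols with aryl halides, extended here to an alkenyl bromide and to site-selective activation within an unprotected 1,3,4-triol.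

**Compound list**
1 | 8-hydroxy-7-methoxy-2H-chromen-2-one (daphnetin 7-methyl ether) | COc1ccc2ccc(=O)oc2c1O | starting material
2 | 3-bromobut-3-en-1-ol | C=C(Br)CCO | starting material
3 | 8-[(3-bromobut-3-en-1-yl)oxy]-7-methoxy-2H-chromen-2-one | C=C(Br)CCOc1c(OC)ccc2ccc(=O)oc12 | intermediate
4 | (3S)-3-hydroxyoxolan-2-one ((S)-α-hydroxy-γ-butyrolactone) | O=C1OCC[C@@H]1O | starting material
5 | (3S)-4-methylpentane-1,3,4-triol | OCC[C@H](O)C(C)(C)O | intermediate
6 | (3S)-1-[(5,7-di-tert-butyl-3-phenyl-2,3-dihydro-1,3-benzoxazol-2-yl)oxy]-4-methylpentane-3,4-diol (both epimers at the aminal carbon) | CC(C)(C)c1cc2N(c3ccccc3)C(OCC[C@H](O)C(C)(C)O)Oc2c(c1)C(C)(C)C | intermediate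
7 | 8-{[(6S)-6,7-dihydroxy-7-methyl-3-methylideneoctyl]oxy}-7-methoxy-2H-chromen-2-one | C=C(CCOc1c(OC)ccc2ccc(=O)oc12)CC[C@H](O)C(C)(C)O | target

**Totals**
Total step count: 3. Longest linear sequence: 2 steps (4 → 5 → 7, or 1 → 3 → 7).

**Steps most likely to fail**

1. Step 3 (the proposed new step). The risks are:
   - condensation at the secondary OH, which would give a branched isomer;
   - nickel C–O coupling of a free OH with 3;
   - addition of the alkyl radical to the coumarin C3–C4 bond;
   - protodebromination of 3.

   Sensitised [2+2] dimerisation of the coumarin is not expected: the coumarin does not absorb at 450 nm, and the triplet energy of the photocatalyst (about 49 kcal/mol) is well below that of the coumarin (about 60 kcal/mol).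

   The fallback uses known chemistry, sets out from 5 (with 3 as partner) and comes back at 7. Triol 5 with acetone, 2,2-dimethoxypropane and PPTS gives the five-membered acetonide 2-[(4S)-2,2,5,5-tetramethyl-1,3-dioxolan-4-yl]ethan-1-ol F1. Appel iodination (I2, PPh3, imidazole, CH2Cl2) gives (4S)-4-(2-iodoethyl)-2,2,5,5-tetramethyl-1,3-dioxolane F2. The established nickel-catalysed reductive cross-electrophile coupling of a primary alkyl iodide with an alkenyl bromide, run electroreductively (NiBr2·glyme, dtbbpy, NaI, DMA, sacrificial zinc anode, constant current), joins F2 and 3 to give 7-methoxy-8-({3-methylidene-5-[(4S)-2,2,5,5-tetramethyl-1,3-dioxolan-4-yl]pentyl}oxy)-2H-chromen-2-one F3. Mild hydrolysis (80% aq. AcOH, 40 °C) then gives 7.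

2. Step 2. The risks are stalling at the mono-adduct on the poorly soluble magnesium tris-alkoxide, and loss of the very water-soluble triol on work-up. The fallback sets out from 4 and comes back at 5. Silylation (TBSCl, imidazole, DMF) gives (3S)-3-{[tert-butyl(dimethyl)silyl]oxy}oxolan-2-one F4. MeMgBr (2.5 equiv, THF) gives the extractable (3S)-3-{[tert-butyl(dimethyl)silyl]oxy}-4-methylpentane-1,4-diol F5; any silyl migration between the oxygens is of no consequence. Methanolysis (HCl from AcCl, MeOH) and evaporation of the volatile silyl ether leave 5.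

3. Step 1. The phenol is flanked on both sides, so the Mitsunobu coupling may be slow and the hydrazide may be alkylated instead. The fallback sets out from 2 and comes back at 3. Tosylation (TsCl, Et3N, DMAP, CH2Cl2) gives 3-bromobut-3-en-1-yl 4-methylbenzenesulfonate F6. Williamson alkylation of the caesium phenoxide of 1 (Cs2CO3, DMF, 50 °C) with F6 gives 3.

**Further compounds**
F1 | step 3 | 2-[(4S)-2,2,5,5-tetramethyl-1,3-dioxolan-4-yl]ethan-1-ol | OCC[C@@H]1OC(C)(C)OC1(C)C
F2 | step 3 | (4S)-4-(2-iodoethyl)-2,2,5,5-tetramethyl-1,3-dioxolane | ICC[C@@H]1OC(C)(C)OC1(C)C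
F3 | step 3 | 7-methoxy-8-({3-methylidene-5-[(4S)-2,2,5,5-tetramethyl-1,3-dioxolan-4-yl]pentyl}oxy)-2H-chromen-2-one | C=C(CCOc1c(OC)ccc2ccc(=O)oc12)CC[C@@H]1OC(C)(C)OC1(C)C
F4 | step 2 | (3S)-3-{[tert-butyl(dimethyl)silyl]oxy}oxolan-2-one | O=C1OCC[C@@H]1O[Si](C)(C)C(C)(C)C
F5 | step 2 | (3S)-3-{[tert-butyl(dimethyl)silyl]oxy}-4-methylpentane-1,4-diol | OCC[C@H](O[Si](C)(C)C(C)(C)C)C(C)(C)O
F6 | step 1 | 3-bromobut-3-en-1-yl 4-methylbenzenesulfonate | C=C(Br)CCOS(=O)(=O)c1ccc(C)cc1
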